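## Analysis of the target

The target is a neolignan built from two oxygen heterocycles. One is a 2-aryl-3-(hydroxymethyl)-7-methoxy-2,3-dihydrobenzofuran, and its C5 is bonded to C2 of a 7-methoxybenzofuran that carries a 3-hydroxypropyl chain at C5. There are two adjacent stereocentres, both in the dihydrofuran ring: C2 (S), bearing the 4-hydroxy-3-methoxyphenyl ring, and C3 (R), bearing CH2OH, in a trans relation. C3 has no acidifying neighbour and is configurationally stable. C2 is a benzylic ether carbon para to a free phenol, so base or oxidant can open the ring through a quinone methide and acid can ionise it. The other sensitive features are three electron-rich arenes, a free guaiacyl phenol and two primary alcohols of similar reactivity. The difficulty is to set C3 absolutely, make C2 follow it, and join two electron-rich halves without exposing the C2–O bond to acid, strong base or oxidant once the phenol is free. The strategy rests on the benzofuran ring: its C3 is a bare CH on C3a, C3a and O1 are the ortho carbon and the oxygen of a 4-(3-hydroxypropyl)-2-methoxyphenol, and its C2 is a carbon at the carboxylic acid oxidation level attached to C5 of the dihydrobenzofuran. The C2=C3 bond can therefore be formed by olefination of an aryl ester with a benzylic phosphorus ylide held on the same ring.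

## Retrosynthetic reasoning

The last operation is removal of the three silyl ethers of 31 to give target 32. No skeletal bond is formed after this, so the free guaiacyl phenol and its quinone-methide chemistry stay out of every bond-forming step.

In 31 the benzofuran is cut at C2=C3 and at the O1–C2 acyl bond, which leads to acid chloride 23 and phosphonium salt 28. This is the only cut that divides the molecule into two halves of similar size, each with its final substitution pattern. A cut at the aryl–aryl bond between the rings would need a metalated and a halogenated partner and a cross-coupling. Forward, the phenol of 28 is acylated to ester 29, the benzylic position is deprotonated to ylide 30, and an intramolecular Wittig reaction closes the furan ring.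

Acid chloride 23 goes back through acid 22 and aldehyde 21 to nitrile 19. The carboxyl carbon is carried as a nitrile for three reasons: it is inert to the enolate alkylation and to the hydride removal of the auxiliary, it deactivates the ring A phenol towards oxidation in the cyclisation, and it is raised to the acid by a hydride reduction and a mild aldehyde oxidation. An ester at this position would need basic hydrolysis, which an aryl silyl ether does not survive.

Nitrile 19 is the bis-silyl ether of phenol 18. In 18 the O1–C2 bond is cut. Forward, the guaiacyl phenol of 16 is oxidised to quinone methide 17, and the ring A phenol adds to its exocyclic carbon. C2 then needs no stereocontrol of its own, because it takes up the trans position relative to the C3 centre already present in 16.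

Bis-phenol 16 comes from 15 by removal of two benzyl ethers, and 15 from imide 14 by reductive removal of the auxiliary. In 14 the bond between the α-carbon and the benzylic CH2 of ring B is cut, giving enolate 13 of imide 12 and benzylic bromide 2. This is the only C–C bond made at the stereocentre, and the R form of auxiliary 10 controls which face of 13 is alkylated. The stereocentre so formed becomes C3 of the target.

Imide 12 is assembled from arylacetic acid 9 and auxiliary 10 through mixed anhydride 11. Acid 9 comes from aldehyde 8, and 8 from allylarene 6 by oxidative cleavage through diol 7. Allylarene 6 is the benzyl ether of 5, and the C–C bond ortho to the phenol of 5 is cut by a Claisen rearrangement of allyl ether 4, made from nitrile 3. Bromide 2 comes from benzylic alcohol 1.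

Salt 28 is cut at the C–P bond to give the ortho-hydroxybenzyl alcohol 27, which comes from aldehyde 26 by reduction. The formyl C–C bond of 26 is cut ortho to the phenol of silyl ether 25, which is made by selective silylation of dihydroconiferyl alcohol 24. The whole benzo ring of the benzofuran, with its methoxy group and side chain, is therefore bought.

## Alternatives that were turned down

Alternative 1: The benzo ring of the benzofuran is disconnected at C7–C7a and built onto an existing 2-aryl furan. A Stobbe-type half-ester A2, carried on a 5-arylfuran-3-yl unit, is heated with Ac2O and NaOAc. The CH2CO2H arm becomes a mixed anhydride, acylates the free α-carbon of the furan, and the resulting ketone is trapped as its enol acetate, giving the 7-acetoxybenzofuran-5-carboxylate A1.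
- For: the regiochemistry is fixed, since the furan α-carbon is the most nucleophilic position and the only one within reach. Oxygen at C7 and a carbon substituent at C5 appear in the right places.
- Against: A1 does not have the target's substituents. The acetate must be exchanged for a methyl ether, and the C5 ester must be extended by two carbons to the hydroxypropyl chain (reduction, two-carbon olefination, alkene hydrogenation beside a benzyl ether, ester reduction). All of this is done on the fully assembled chiral compound. The furan aldehyde leading to A2 needs a cross-coupling of its own, and the strongly basic condensation and hot anhydride act on a substrate that already holds both stereocentres.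
- Comparison: Alternative 1 is stronger on one point, because its ring closure is a robust thermal acylation that does not depend on the electrophilicity of an electron-rich ester carbonyl. The chosen route offers convergence instead: the benzo ring arrives with both substituents in final form from 24, and only desilylation follows the coupling.

Alternative 2: The dihydrobenzofuran is disconnected at C3–C3a by a ring contraction. The (2S)-flavanone A4 is treated with PhI(OAc)2 (trivalent iodine) and H2SO4 in trimethyl orthoformate. The ketal enol ether is iodinated at C3, the fused aryl carbon migrates from C4 to C3 as PhI leaves, and the trans 2-aryl-2,3-dihydrobenzofuran-3-carboxylate A3 results.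
- For: one stereocentre controls both, because the shift is stereospecific. The C3 ester is at the right level for reduction to CH2OH, and the bromide at C5 is a handle for the other half. The dihydrobenzofuran half could well take fewer steps than the auxiliary sequence used here, and on that point this alternative is stronger.
- Against: flavanones racemise by reversible opening to the 2'-hydroxychalcone, and the contraction runs in strong acid, so the single controlling centre is at risk in the step that relies on it. Ring B must be deactivated as a mesylate to stop migration of the C2 aryl group and ring iodination. The mesylate must later be removed next to a β-aryloxy ester that opens by E1cB. The benzofuran still has to be built separately and joined to the bromide by a cross-coupling.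
- Comparison: the chosen route sets C3 at a carbon that cannot epimerise, and joins the halves in the ring-forming step itself, without a transition metal.

Alternative 3: Both dihydrofuran bonds (C3–C3a and O1–C2) are disconnected at once. Horseradish peroxidase with H2O2 oxidises feruloyl imide A7 (bearing the auxiliary enantiomer that favours the target's configuration) and benzofuran phenol A6 to phenoxyl radicals. The side-chain β-carbon of A7 couples with the ortho carbon of A6, the rearomatised phenol adds to the quinone methide, and the imide A5 forms with the complete skeleton.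
- For: this is by far the shortest and most convergent plan, it needs no protecting groups, and it follows the biosynthetic logic. On step and atom economy it is clearly superior to the chosen route.
- Against: nothing in the structures enforces cross-coupling. The radical of A7 couples with itself at least as easily, through several positions. The radical of A6 is delocalised over its stilbene-like benzofuran and can react at benzofuran C3 or dimerise. A remote auxiliary on an acyclic radical gives only moderate facial bias, so diastereomers would have to be separated to reach one enantiomer. The imide must then be reduced at an acidic, β-aryloxy position beside free phenols.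
- Comparison: the chosen route is much longer, but every bond is made between partners that can react in only one way, and enantiomeric purity rests on an auxiliary alkylation.

Key step: step 20

Assumption: the carboxyl carbon at C5 of the dihydrobenzofuran is carried as a nitrile, and compounds 1, 3, 10 and 24 are taken as purchasable.

## Route

Step 1
Reactants: 1 4-(benzyloxy)-3-methoxybenzyl alcohol
Product: 2 4-(benzyloxy)-3-methoxybenzyl bromide
Conditions: PBr3 (0.4 equiv), Et2O, 0 °C
Reagents that add atoms: phosphorus tribromide, BrP(Br)Br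
Why: The benzylic alcohol is activated as a phosphite ester and displaced by bromide, helped by the para oxygen; the aryl benzyl ether is inert under these cold, short conditions.

Step 2
Reactants: 3 4-hydroxy-3-methoxybenzonitrile
Product: 4 3-methoxy-4-(prop-2-en-1-yloxy)benzonitrile
Conditions: allyl bromide, K2CO3, acetone, reflux
Reagents that add atoms: allyl bromide, C=CCBr
Why: Williamson ether synthesis; the acidic cyano-substituted phenol is alkylated at oxygen by the allylic bromide.

Step 3
Reactants: 4 3-methoxy-4-(prop-2-en-1-yloxy)benzonitrile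
Product: 5 4-hydroxy-3-methoxy-5-(prop-2-en-1-yl)benzonitrile
Conditions: N,N-diethylaniline, 200 °C
Reagents that add atoms: none
Why: Aromatic Claisen rearrangement ([3,3] shift, then tautomerisation) places the allyl group on the only free ortho carbon; the para position is blocked by the nitrile, so no further migration can follow.

Step 4
Reactants: 5 4-hydroxy-3-methoxy-5-(prop-2-en-1-yl)benzonitrile
Product: 6 4-(benzyloxy)-3-methoxy-5-(prop-2-en-1-yl)benzonitrile
Conditions: BnBr, K2CO3, DMF, 60 °C
Reagents that add atoms: benzyl bromide, BrCc1ccccc1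
Why: Williamson ether synthesis; a benzyl ether is chosen because an alkyl ether next to the future enolate cannot migrate, and because it leaves together with the ring B benzyl group in one later operation.

Step 5
Reactants: 6 4-(benzyloxy)-3-methoxy-5-(prop-2-en-1-yl)benzonitrile
Product: 8 2-[2-(benzyloxy)-5-cyano-3-methoxyphenyl]acetaldehyde, via vicinal diol 7 (not isolated)
Conditions: OsO4 (cat.), NaIO4, 2,6-lutidine, dioxane–H2O, rt
Reagents that add atoms: osmium tetroxide, O=[Os](=O)(=O)=O (delivers the oxygen atoms); sodium periodate, [Na+].[O-]I(=O)(=O)=O (restores them)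
Why: Lemieux–Johnson oxidation: catalytic dihydroxylation of the terminal alkene to 7 and periodate cleavage of the glycol; the lutidine buffer suppresses over-oxidation, and the enolisable arylacetaldehyde is used at once.

Step 6
Reactants: 8 2-[2-(benzyloxy)-5-cyano-3-methoxyphenyl]acetaldehyde
Product: 9 2-[2-(benzyloxy)-5-cyano-3-methoxyphenyl]acetic acid
Conditions: NaClO2, NaH2PO4, 2-methyl-2-butene, t-BuOH–H2O, 0 °C to rt
Reagents that add atoms: sodium chlorite, [Na+].[O-]Cl=O
Why: Pinnick oxidation; the alkene scavenger removes hypochlorous acid before it can chlorinate the ring, and nitrile and benzyl ether are untouched.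

Step 7
Reactants: 9 2-[2-(benzyloxy)-5-cyano-3-methoxyphenyl]acetic acid, 10 (4R)-4-benzyl-1,3-oxazolidin-2-one
Product: 12 (4R)-4-benzyl-3-{2-[2-(benzyloxy)-5-cyano-3-methoxyphenyl]acetyl}-1,3-oxazolidin-2-one, via mixed pivalic anhydride 11 (not isolated)
Conditions: t-BuCOCl, Et3N, THF, −20 °C; then LiCl, 10, −20 °C to rt
Reagents that add atoms: none
Why: N-Acylation of the oxazolidinone through the mixed anhydride with LiCl/Et3N activation; the nucleophile attacks the unhindered arylacetyl carbonyl and not the pivaloyl one.

Step 8
Reactants: 12 (4R)-4-benzyl-3-{2-[2-(benzyloxy)-5-cyano-3-methoxyphenyl]acetyl}-1,3-oxazolidin-2-one, 2 4-(benzyloxy)-3-methoxybenzyl bromide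
Product: 14 (4R)-4-benzyl-3-{(2R)-2-[2-(benzyloxy)-5-cyano-3-methoxyphenyl]-3-[4-(benzyloxy)-3-methoxyphenyl]propanoyl}-1,3-oxazolidin-2-one, via sodium enolate 13 (not isolated)
Conditions: NaN(SiMe3)2 (1.05 equiv), THF, −78 °C; then 2, −78 to −40 °C
Reagents that add atoms: none
Why: Evans alkylation: the chelated Z-enolate 13 is shielded on one face by the benzyl group of the (R)-auxiliary, so bromide 2 enters from the other face and sets the (R) centre that becomes C3 of the target. The reactive benzylic bromide allows −78 °C, where the product is not epimerised and the nitrile is not attacked.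

Step 9
Reactants: 14 (4R)-4-benzyl-3-{(2R)-2-[2-(benzyloxy)-5-cyano-3-methoxyphenyl]-3-[4-(benzyloxy)-3-methoxyphenyl]propanoyl}-1,3-oxazolidin-2-one
Product: 15 4-(benzyloxy)-3-{(2R)-1-[4-(benzyloxy)-3-methoxyphenyl]-3-hydroxypropan-2-yl}-5-methoxybenzonitrile
Conditions: LiBH4, MeOH (1 equiv), Et2O–THF, 0 °C
Reagents that add atoms: none
Why: Reductive cleavage of the N-acyl oxazolidinone at the exocyclic carbonyl; LiBH4 leaves the nitrile and the benzyl ethers alone, no enolisation occurs, so the configuration is kept, and the auxiliary is released for recovery.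

Step 10
Reactants: 15 4-(benzyloxy)-3-{(2R)-1-[4-(benzyloxy)-3-methoxyphenyl]-3-hydroxypropan-2-yl}-5-methoxybenzonitrile
Product: 16 4-hydroxy-3-[(2R)-1-hydroxy-3-(4-hydroxy-3-methoxyphenyl)propan-2-yl]-5-methoxybenzonitrile
Conditions: H2 (1 atm), 10% Pd/C, EtOAc–EtOH, rt
Reagents that add atoms: none
Why: Hydrogenolysis of the two aryl benzyl ethers, which in neutral solvent at atmospheric pressure is much faster than reduction of an aryl nitrile; the reaction is stopped once both ethers are gone.

Step 11
Reactants: 16 4-hydroxy-3-[(2R)-1-hydroxy-3-(4-hydroxy-3-methoxyphenyl)propan-2-yl]-5-methoxybenzonitrile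
Product: 18 (2S,3R)-2-(4-hydroxy-3-methoxyphenyl)-3-(hydroxymethyl)-7-methoxy-2,3-dihydro-1-benzofuran-5-carbonitrile, via quinone methide 17 (not isolated)
Conditions: Ag2O (1.5 equiv), acetone–CH2Cl2, rt, dark
Reagents that add atoms: none
Why: Ag2O oxidises the 4-alkyl-2-methoxyphenol unit to para-quinone methide 17, while the ring A phenol, para to the nitrile, is much harder to oxidise; the ring A phenol then adds to the exocyclic carbon in a 5-exo-trig closure, the same event that closes the ring in oxidative phenylcoumaran formation. The new C2 centre is set trans to the CH2OH of the fixed C3 centre, because the aryl group avoids eclipsing it in the envelope transition state and because reversible reopening would also lead to the trans isomer.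

Step 12
Reactants: 18 (2S,3R)-2-(4-hydroxy-3-methoxyphenyl)-3-(hydroxymethyl)-7-methoxy-2,3-dihydro-1-benzofuran-5-carbonitrile
Product: 19 (2S,3R)-2-[4-(tert-butyldimethylsilyloxy)-3-methoxyphenyl]-3-[(tert-butyldimethylsilyloxy)methyl]-7-methoxy-2,3-dihydro-1-benzofuran-5-carbonitrile
Conditions: TBSCl (2.5 equiv), imidazole, DMF, rt
Reagents that add atoms: tert-butyldimethylsilyl chloride, CC(C)(C)[Si](C)(C)Cl
Why: Standard silylation of the phenol and the primary alcohol; capping the phenol also shuts off the quinone-methide opening at C2 for all later steps.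

Step 13
Reactants: 19 (2S,3R)-2-[4-(tert-butyldimethylsilyloxy)-3-methoxyphenyl]-3-[(tert-butyldimethylsilyloxy)methyl]-7-methoxy-2,3-dihydro-1-benzofuran-5-carbonitrile
Product: 21 (2S,3R)-2-[4-(tert-butyldimethylsilyloxy)-3-methoxyphenyl]-3-[(tert-butyldimethylsilyloxy)methyl]-7-methoxy-2,3-dihydro-1-benzofuran-5-carbaldehyde, via aluminium iminate 20 (not isolated)
Conditions: i-Bu2AlH (1.3 equiv), CH2Cl2, −78 °C; then 1 M aq. tartaric acid, 0 °C
Reagents that add atoms: water, O
Why: One hydride adds to the nitrile and the N-aluminated imine 20 resists further reduction at low temperature; cold dilute acid hydrolyses it to the aldehyde without touching the silyl ethers.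

Step 14
Reactants: 21 (2S,3R)-2-[4-(tert-butyldimethylsilyloxy)-3-methoxyphenyl]-3-[(tert-butyldimethylsilyloxy)methyl]-7-methoxy-2,3-dihydro-1-benzofuran-5-carbaldehyde
Product: 22 (2S,3R)-2-[4-(tert-butyldimethylsilyloxy)-3-methoxyphenyl]-3-[(tert-butyldimethylsilyloxy)methyl]-7-methoxy-2,3-dihydro-1-benzofuran-5-carboxylic acid
Conditions: NaClO2, NaH2PO4, 2-methyl-2-butene, t-BuOH–THF–H2O, rt
Reagents that add atoms: sodium chlorite, [Na+].[O-]Cl=O
Why: Pinnick oxidation in a weakly acidic buffer gives the acid without the hydroxide that would cleave the aryl silyl ether.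

Step 15
Reactants: 22 (2S,3R)-2-[4-(tert-butyldimethylsilyloxy)-3-methoxyphenyl]-3-[(tert-butyldimethylsilyloxy)methyl]-7-methoxy-2,3-dihydro-1-benzofuran-5-carboxylic acid
Product: 23 (2S,3R)-2-[4-(tert-butyldimethylsilyloxy)-3-methoxyphenyl]-3-[(tert-butyldimethylsilyloxy)methyl]-7-methoxy-2,3-dihydro-1-benzofuran-5-carbonyl chloride
Conditions: 1-chloro-N,N,2-trimethylprop-1-en-1-amine (1.2 equiv), CH2Cl2, 0 °C to rt; concentrated and used crude
Reagents that add atoms: 1-chloro-N,N,2-trimethylprop-1-en-1-amine, CC(C)=C(Cl)N(C)C
Why: The α-chloroenamine (Ghosez reagent) turns the acid into its chloride under neutral conditions; no HCl is set free, so both silyl ethers survive, and the amide by-product is inert in the next step.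

Step 16
Reactants: 24 4-(3-hydroxypropyl)-2-methoxyphenol (dihydroconiferyl alcohol)
Product: 25 4-[3-(tert-butyldiphenylsilyloxy)propyl]-2-methoxyphenol
Conditions: TBDPSCl (1.05 equiv), imidazole, CH2Cl2, 0 °C
Reagents that add atoms: tert-butyldiphenylsilyl chloride, CC(C)(C)[Si](Cl)(c1ccccc1)c1ccccc1
Why: With one equivalent of the bulky chlorosilane the primary alcohol should be silylated faster than the phenol flanked by a methoxy group.

Step 17
Reactants: 25 4-[3-(tert-butyldiphenylsilyloxy)propyl]-2-methoxyphenol
Product: 26 5-[3-(tert-butyldiphenylsilyloxy)propyl]-2-hydroxy-3-methoxybenzaldehyde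
Conditions: MgCl2, Et3N, (CH2O)n, MeCN, reflux
Reagents that add atoms: paraformaldehyde (as formaldehyde), C=O
Why: Magnesium-mediated ortho-formylation: the magnesium phenoxide of 25 binds formaldehyde and delivers it to the only free ortho carbon, and hydride transfer to a second formaldehyde raises the hydroxymethyl stage to the aldehyde.

Step 18
Reactants: 26 5-[3-(tert-butyldiphenylsilyloxy)propyl]-2-hydroxy-3-methoxybenzaldehyde
Product: 27 4-[3-(tert-butyldiphenylsilyloxy)propyl]-2-(hydroxymethyl)-6-methoxyphenol
Conditions: NaBH4, THF–MeOH, 0 °C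
Reagents that add atoms: none
Why: Borohydride reduction of the aldehyde; the silyl ether is inert.

Step 19
Reactants: 27 4-[3-(tert-butyldiphenylsilyloxy)propyl]-2-(hydroxymethyl)-6-methoxyphenol
Product: 28 {5-[3-(tert-butyldiphenylsilyloxy)propyl]-2-hydroxy-3-methoxybenzyl}triphenylphosphonium bromide
Conditions: PPh3·HBr (1.05 equiv), MeCN, reflux
Reagents that add atoms: triphenylphosphine hydrobromide, [PH+](c1ccccc1)(c1ccccc1)c1ccccc1.[Br-]
Why: Acid-promoted loss of water from the ortho-hydroxybenzylic position and capture of the electrophilic carbon by PPh3 is the standard way to (2-hydroxybenzyl)phosphonium salts; only the benzylic alcohol reacts, and TBDPS is the most acid-tolerant of the common silyl ethers.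

Step 20
Reactants: 23 (2S,3R)-2-[4-(tert-butyldimethylsilyloxy)-3-methoxyphenyl]-3-[(tert-butyldimethylsilyloxy)methyl]-7-methoxy-2,3-dihydro-1-benzofuran-5-carbonyl chloride, 28 {5-[3-(tert-butyldiphenylsilyloxy)propyl]-2-hydroxy-3-methoxybenzyl}triphenylphosphonium bromide
Product: 31 (2S,3R)-5-{5-[3-(tert-butyldiphenylsilyloxy)propyl]-7-methoxy-1-benzofuran-2-yl}-2-[4-(tert-butyldimethylsilyloxy)-3-methoxyphenyl]-3-[(tert-butyldimethylsilyloxy)methyl]-7-methoxy-2,3-dihydro-1-benzofuran (tris-silyl ether of the target), via acylated phosphonium bromide 29 (not isolated), via phosphorus ylide 30 (not isolated)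
Conditions: 28 (1.1 equiv), Et3N (4 equiv), toluene, rt; 23 added slowly; then reflux
Reagents that add atoms: none
Why: Et3N turns the phenol of 28 into its phenoxide, which 23 acylates at oxygen to give aryl ester 29. A second equivalent of Et3N removes a benzylic proton next to phosphorus and gives the semi-stabilised ylide 30. The ylide carbon adds to the ester carbonyl five atoms away, and the four-membered P–O ring so formed collapses with loss of triphenylphosphine oxide, creating the C2=C3 double bond. The closest known reaction type is the intramolecular Wittig olefination of O-acylated (2-hydroxybenzyl)triphenylphosphonium salts to 2-arylbenzofurans, which is established for aroyl chlorides. The furan ring closes by a 5-exo-trig attack of carbon on the ester C=O and is aromatic as soon as the phosphine oxide leaves. No stereocentre is formed, and the two existing ones are safe, because neither carries an acidifying group and the para phenol is silylated, so Et3N can cause neither enolisation nor quinone-methide opening. The step needs O-acylation to come before ylide formation and ring closure to come before a second acylation at carbon. The much more acidic phenol, the weak base, and slow addition of 23 as the limiting component to the pre-formed phenoxide should secure both.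

Step 21
Reactants: 31 (2S,3R)-5-{5-[3-(tert-butyldiphenylsilyloxy)propyl]-7-methoxy-1-benzofuran-2-yl}-2-[4-(tert-butyldimethylsilyloxy)-3-methoxyphenyl]-3-[(tert-butyldimethylsilyloxy)methyl]-7-methoxy-2,3-dihydro-1-benzofuran
Product: 32 4-[(2S,3R)-3-(hydroxymethyl)-5-[5-(3-hydroxypropyl)-7-methoxy-1-benzofuran-2-yl]-7-methoxy-2,3-dihydro-1-benzofuran-2-yl]-2-methoxyphenol (CNP0308311.1)
Conditions: Bu4NF (4 equiv), AcOH (4 equiv), THF, 0 °C to rt
Reagents that add atoms: none
Why: Fluoride cleaves the aryl and alkyl TBS ethers and the TBDPS ether in one operation; the acetic acid buffer keeps the liberated phenol protonated, so the C2–O bond is not opened through a quinone methide.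

## Compound list

1 | 4-(benzyloxy)-3-methoxybenzyl alcohol | COc1cc(CO)ccc1OCc1ccccc1 | starting material
2 | 4-(benzyloxy)-3-methoxybenzyl bromide | COc1cc(CBr)ccc1OCc1ccccc1 | intermediate
3 | 4-hydroxy-3-methoxybenzonitrile | COc1cc(C#N)ccc1O | starting material
4 | 3-methoxy-4-(prop-2-en-1-yloxy)benzonitrile | COc1cc(C#N)ccc1OCC=C | intermediate
5 | 4-hydroxy-3-methoxy-5-(prop-2-en-1-yl)benzonitrile | COc1cc(C#N)cc(CC=C)c1O | intermediate
6 | 4-(benzyloxy)-3-methoxy-5-(prop-2-en-1-yl)benzonitrile | COc1cc(C#N)cc(CC=C)c1OCc1ccccc1 | intermediate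
7 | 4-(benzyloxy)-3-(2,3-dihydroxypropyl)-5-methoxybenzonitrile (racemic at the carbinol, not isolated) | COc1cc(C#N)cc(CC(O)CO)c1OCc1ccccc1 | intermediate
8 | 2-[2-(benzyloxy)-5-cyano-3-methoxyphenyl]acetaldehyde | COc1cc(C#N)cc(CC=O)c1OCc1ccccc1 | intermediate
9 | 2-[2-(benzyloxy)-5-cyano-3-methoxyphenyl]acetic acid | COc1cc(C#N)cc(CC(=O)O)c1OCc1ccccc1 | intermediate
10 | (4R)-4-benzyl-1,3-oxazolidin-2-one | O=C1N[C@H](Cc2ccccc2)CO1 | starting material
11 | 2-[2-(benzyloxy)-5-cyano-3-methoxyphenyl]acetic pivalic anhydride (not isolated) | COc1cc(C#N)cc(CC(=O)OC(=O)C(C)(C)C)c1OCc1ccccc1 | intermediate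
12 | (4R)-4-benzyl-3-{2-[2-(benzyloxy)-5-cyano-3-methoxyphenyl]acetyl}-1,3-oxazolidin-2-one | COc1cc(C#N)cc(CC(=O)N2C(=O)OC[C@H]2Cc2ccccc2)c1OCc1ccccc1 | intermediate
13 | sodium (Z)-enolate of 12 (not isolated) | COc1cc(C#N)cc(/C=C(\[O-])N2C(=O)OC[C@H]2Cc2ccccc2)c1OCc1ccccc1.[Na+] | intermediate
14 | (4R)-4-benzyl-3-{(2R)-2-[2-(benzyloxy)-5-cyano-3-methoxyphenyl]-3-[4-(benzyloxy)-3-methoxyphenyl]propanoyl}-1,3-oxazolidin-2-one | COc1cc(C#N)cc([C@@H](Cc2ccc(OCc3ccccc3)c(OC)c2)C(=O)N2C(=O)OC[C@H]2Cc2ccccc2)c1OCc1ccccc1 | intermediate
15 | 4-(benzyloxy)-3-{(2R)-1-[4-(benzyloxy)-3-methoxyphenyl]-3-hydroxypropan-2-yl}-5-methoxybenzonitrile | COc1cc(C#N)cc([C@@H](Cc2ccc(OCc3ccccc3)c(OC)c2)CO)c1OCc1ccccc1 | intermediate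
16 | 4-hydroxy-3-[(2R)-1-hydroxy-3-(4-hydroxy-3-methoxyphenyl)propan-2-yl]-5-methoxybenzonitrile | COc1cc(C#N)cc([C@@H](Cc2ccc(O)c(OC)c2)CO)c1O | intermediate
17 | 4-hydroxy-3-[(2R)-1-hydroxy-3-(3-methoxy-4-oxocyclohexa-2,5-dien-1-ylidene)propan-2-yl]-5-methoxybenzonitrile (quinone methide, not isolated) | COc1cc(C#N)cc([C@@H](C=C2C=CC(=O)C(OC)=C2)CO)c1O | intermediate
18 | (2S,3R)-2-(4-hydroxy-3-methoxyphenyl)-3-(hydroxymethyl)-7-methoxy-2,3-dihydro-1-benzofuran-5-carbonitrile | COc1cc([C@H]2Oc3c(OC)cc(C#N)cc3[C@@H]2CO)ccc1O | intermediate
19 | (2S,3R)-2-[4-(tert-butyldimethylsilyloxy)-3-methoxyphenyl]-3-[(tert-butyldimethylsilyloxy)methyl]-7-methoxy-2,3-dihydro-1-benzofuran-5-carbonitrile | COc1cc([C@H]2Oc3c(OC)cc(C#N)cc3[C@@H]2CO[Si](C)(C)C(C)(C)C)ccc1O[Si](C)(C)C(C)(C)C | intermediate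
20 | N-(diisobutylaluminio)imine of aldehyde 21 (not isolated) | COc1cc([C@H]2Oc3c(OC)cc(C=N[Al](CC(C)C)CC(C)C)cc3[C@@H]2CO[Si](C)(C)C(C)(C)C)ccc1O[Si](C)(C)C(C)(C)C | intermediate
21 | (2S,3R)-2-[4-(tert-butyldimethylsilyloxy)-3-methoxyphenyl]-3-[(tert-butyldimethylsilyloxy)methyl]-7-methoxy-2,3-dihydro-1-benzofuran-5-carbaldehyde | COc1cc([C@H]2Oc3c(OC)cc(C=O)cc3[C@@H]2CO[Si](C)(C)C(C)(C)C)ccc1O[Si](C)(C)C(C)(C)C | intermediate
22 | (2S,3R)-2-[4-(tert-butyldimethylsilyloxy)-3-methoxyphenyl]-3-[(tert-butyldimethylsilyloxy)methyl]-7-methoxy-2,3-dihydro-1-benzofuran-5-carboxylic acid | COc1cc([C@H]2Oc3c(OC)cc(C(=O)O)cc3[C@@H]2CO[Si](C)(C)C(C)(C)C)ccc1O[Si](C)(C)C(C)(C)C | intermediate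
23 | (2S,3R)-2-[4-(tert-butyldimethylsilyloxy)-3-methoxyphenyl]-3-[(tert-butyldimethylsilyloxy)methyl]-7-methoxy-2,3-dihydro-1-benzofuran-5-carbonyl chloride | COc1cc([C@H]2Oc3c(OC)cc(C(Cl)=O)cc3[C@@H]2CO[Si](C)(C)C(C)(C)C)ccc1O[Si](C)(C)C(C)(C)C | intermediate
24 | 4-(3-hydroxypropyl)-2-methoxyphenol (dihydroconiferyl alcohol) | COc1cc(CCCO)ccc1O | starting material
25 | 4-[3-(tert-butyldiphenylsilyloxy)propyl]-2-methoxyphenol | COc1cc(CCCO[Si](c2ccccc2)(c2ccccc2)C(C)(C)C)ccc1O | intermediate
26 | 5-[3-(tert-butyldiphenylsilyloxy)propyl]-2-hydroxy-3-methoxybenzaldehyde | COc1cc(CCCO[Si](c2ccccc2)(c2ccccc2)C(C)(C)C)cc(C=O)c1O | intermediate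
27 | 4-[3-(tert-butyldiphenylsilyloxy)propyl]-2-(hydroxymethyl)-6-methoxyphenol | COc1cc(CCCO[Si](c2ccccc2)(c2ccccc2)C(C)(C)C)cc(CO)c1O | intermediate
28 | {5-[3-(tert-butyldiphenylsilyloxy)propyl]-2-hydroxy-3-methoxybenzyl}triphenylphosphonium bromide | COc1cc(CCCO[Si](c2ccccc2)(c2ccccc2)C(C)(C)C)cc(C[P+](c2ccccc2)(c2ccccc2)c2ccccc2)c1O.[Br-] | intermediate
29 | O-acylated phosphonium bromide: aryl ester of 28 with the acyl group of 23 (not isolated) | COc1cc([C@H]2Oc3c(OC)cc(C(=O)Oc4c(OC)cc(CCCO[Si](c5ccccc5)(c5ccccc5)C(C)(C)C)cc4C[P+](c4ccccc4)(c4ccccc4)c4ccccc4)cc3[C@@H]2CO[Si](C)(C)C(C)(C)C)ccc1O[Si](C)(C)C(C)(C)C.[Br-] | intermediate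
30 | phosphorus ylide derived from 29 (not isolated) | COc1cc([C@H]2Oc3c(OC)cc(C(=O)Oc4c(OC)cc(CCCO[Si](c5ccccc5)(c5ccccc5)C(C)(C)C)cc4C=P(c4ccccc4)(c4ccccc4)c4ccccc4)cc3[C@@H]2CO[Si](C)(C)C(C)(C)C)ccc1O[Si](C)(C)C(C)(C)C | intermediate
31 | (2S,3R)-5-{5-[3-(tert-butyldiphenylsilyloxy)propyl]-7-methoxy-1-benzofuran-2-yl}-2-[4-(tert-butyldimethylsilyloxy)-3-methoxyphenyl]-3-[(tert-butyldimethylsilyloxy)methyl]-7-methoxy-2,3-dihydro-1-benzofuran | COc1cc([C@H]2Oc3c(OC)cc(-c4cc5cc(CCCO[Si](c6ccccc6)(c6ccccc6)C(C)(C)C)cc(OC)c5o4)cc3[C@@H]2CO[Si](C)(C)C(C)(C)C)ccc1O[Si](C)(C)C(C)(C)C | intermediate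
32 | 4-[(2S,3R)-3-(hydroxymethyl)-5-[5-(3-hydroxypropyl)-7-methoxy-1-benzofuran-2-yl]-7-methoxy-2,3-dihydro-1-benzofuran-2-yl]-2-methoxyphenol | COc1cc([C@H]2Oc3c(OC)cc(-c4cc5cc(CCCO)cc(OC)c5o4)cc3[C@@H]2CO)ccc1O | target

## Step count and least certain steps

Total: 21 steps. Longest linear sequence: 16 steps (steps 2 to 15, then 20 and 21, from 3 to 32).

Step 20 (key step). The most likely failures are acylation of the ylide carbon by a second molecule of 23 in competition with ring closure, and slow attack of the semi-stabilised ylide on an electron-rich, hindered aryl ester carbonyl, which would leave time for ester cleavage. The fallback sets out from aldehyde 21 and salt 28. Double deprotonation of 28 with LiN(SiMe3)2 in THF and intermolecular Wittig olefination of 21 should give the 2-hydroxystilbene F1 as an E/Z mixture. Iodine with K2CO3 in THF should then cyclise the phenol onto the alkene and eliminate HI from either isomer, giving 31, where the route is rejoined.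

Step 11. The oxidation may go on to the product phenol, or phenoxyl radical coupling may compete with clean two-electron oxidation; the trans preference in the ring closure may also be incomplete. The fallback sets out from acid 9 and forms the O1–C2 bond by ionisation of a benzylic alcohol, with no oxidant. Acid 9 is attached to (4S)-4-benzyl-1,3-oxazolidin-2-one to give the enantiomeric-auxiliary imide F2. A boron aldol reaction (Bu2BOTf, i-Pr2NEt) with 4-(benzyloxy)-3-methoxybenzaldehyde gives the syn aldol adduct F3, in which the α-carbon has the same spatial arrangement as in 14. LiBH4 gives the 1,3-diol F4, and hydrogenolysis of the benzyl ethers gives the phenolic triol F5. A catalytic amount of TsOH then ionises the benzylic alcohol and closes the ring to the trans product 18, where the route is rejoined.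

Step 10. The nitrile may be partly reduced before the second benzyl ether is cleaved. The fallback replaces reductive cleavage by Lewis-acid dealkylation: 15 is treated with BCl3 and pentamethylbenzene as benzyl-cation scavenger in CH2Cl2 at −78 °C and should give 16 directly; no new compound arises (F0).

Step 17. Formylation may be slow, because the neighbouring methoxy group competes for magnesium, and methylene-bridged diaryl by-products may form. The fallback sets out from 25. Heating with PhB(OH)2 and paraformaldehyde in toluene with a catalytic amount of propionic acid and removal of water gives the benzodioxaborin F6. Exchange with propane-1,3-diol releases 27, so the route is rejoined after step 18 without passing through 26.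

Step 19. The TBDPS ether may be partly lost under the acidic conditions. The fallback moves the protection behind the phosphonium formation. From 27, the reaction with PPh3·HBr is run in MeCN containing methanol so that the silyl ether is removed completely, giving the hydroxypropyl phosphonium bromide F7. Silylation of the aliphatic hydroxyl group of F7 with TBDPSCl and imidazole then gives 28.

## Further compounds

F1 | step 20 | (2S,3R)-5-{2-[5-(3-(tert-butyldiphenylsilyloxy)propyl)-2-hydroxy-3-methoxyphenyl]ethenyl}-2-[4-(tert-butyldimethylsilyloxy)-3-methoxyphenyl]-3-[(tert-butyldimethylsilyloxy)methyl]-7-methoxy-2,3-dihydro-1-benzofuran (E/Z mixture, drawn as E) | COc1cc([C@H]2Oc3c(OC)cc(/C=C/c4cc(CCCO[Si](c5ccccc5)(c5ccccc5)C(C)(C)C)cc(OC)c4O)cc3[C@@H]2CO[Si](C)(C)C(C)(C)C)ccc1O[Si](C)(C)C(C)(C)C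
F2 | step 11 | (4S)-4-benzyl-3-{2-[2-(benzyloxy)-5-cyano-3-methoxyphenyl]acetyl}-1,3-oxazolidin-2-one | COc1cc(C#N)cc(CC(=O)N2C(=O)OC[C@@H]2Cc2ccccc2)c1OCc1ccccc1
F3 | step 11 | (4S)-4-benzyl-3-{(2S,3S)-2-[2-(benzyloxy)-5-cyano-3-methoxyphenyl]-3-[4-(benzyloxy)-3-methoxyphenyl]-3-hydroxypropanoyl}-1,3-oxazolidin-2-one | COc1cc(C#N)cc([C@@H]([C@H](O)c2ccc(OCc3ccccc3)c(OC)c2)C(=O)N2C(=O)OC[C@@H]2Cc2ccccc2)c1OCc1ccccc1
F4 | step 11 | 4-(benzyloxy)-3-{(1S,2R)-1-[4-(benzyloxy)-3-methoxyphenyl]-1,3-dihydroxypropan-2-yl}-5-methoxybenzonitrile | COc1cc(C#N)cc([C@@H]([C@H](O)c2ccc(OCc3ccccc3)c(OC)c2)CO)c1OCc1ccccc1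
F5 | step 11 | 3-[(1S,2R)-1,3-dihydroxy-1-(4-hydroxy-3-methoxyphenyl)propan-2-yl]-4-hydroxy-5-methoxybenzonitrile | COc1cc(C#N)cc([C@@H]([C@H](O)c2ccc(O)c(OC)c2)CO)c1O
F0 | step 10 | none | none
F6 | step 17 | 6-[3-(tert-butyldiphenylsilyloxy)propyl]-8-methoxy-2-phenyl-4H-1,3,2-benzodioxaborinine | COc1cc(CCCO[Si](c2ccccc2)(c2ccccc2)C(C)(C)C)cc2c1OB(c1ccccc1)OC2
F7 | step 19 | [2-hydroxy-5-(3-hydroxypropyl)-3-methoxybenzyl]triphenylphosphonium bromide | COc1cc(CCCO)cc(C[P+](c2ccccc2)(c2ccccc2)c2ccccc2)c1O.[Br-]
A1 | alternative 1 | methyl 7-acetoxy-2-{(2S,3R)-2-[4-(benzyloxy)-3-methoxyphenyl]-3-[(tert-butyldimethylsilyloxy)methyl]-7-methoxy-2,3-dihydro-1-benzofuran-5-yl}-1-benzofuran-5-carboxylate | COc1cc([C@H]2Oc3c(OC)cc(-c4cc5cc(C(=O)OC)cc(OC(C)=O)c5o4)cc3[C@@H]2CO[Si](C)(C)C(C)(C)C)ccc1OCc1ccccc1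
A2 | alternative 1 | (E)-4-{5-[(2S,3R)-2-[4-(benzyloxy)-3-methoxyphenyl]-3-[(tert-butyldimethylsilyloxy)methyl]-7-methoxy-2,3-dihydro-1-benzofuran-5-yl]furan-3-yl}-3-(methoxycarbonyl)but-3-enoic acid | COc1cc([C@H]2Oc3c(OC)cc(-c4cc(/C=C(\CC(=O)O)C(=O)OC)co4)cc3[C@@H]2CO[Si](C)(C)C(C)(C)C)ccc1OCc1ccccc1
A3 | alternative 2 | methyl trans-(2S,3S)-5-bromo-7-methoxy-2-[3-methoxy-4-(methylsulfonyloxy)phenyl]-2,3-dihydro-1-benzofuran-3-carboxylate | COc1cc([C@H]2Oc3c(OC)cc(Br)cc3[C@@H]2C(=O)OC)ccc1OS(C)(=O)=O
A4 | alternative 2 | (2S)-6-bromo-8-methoxy-2-[3-methoxy-4-(methylsulfonyloxy)phenyl]-2,3-dihydro-4H-chromen-4-one | COc1cc([C@H]2Oc3c(OC)cc(Br)cc3C(=O)C2)ccc1OS(C)(=O)=O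
A5 | alternative 3 | 4-benzyl-3-{(2S,3S)-2-(4-hydroxy-3-methoxyphenyl)-5-[5-(3-hydroxypropyl)-7-methoxy-1-benzofuran-2-yl]-7-methoxy-2,3-dihydro-1-benzofuran-3-carbonyl}-1,3-oxazolidin-2-one (the structures of A5 and A7 do not show the hand of the auxiliary) | COc1cc([C@H]2Oc3c(OC)cc(-c4cc5cc(CCCO)cc(OC)c5o4)cc3[C@@H]2C(=O)N6C(=O)OCC6Cc7ccccc7)ccc1O
A6 | alternative 3 | 4-[5-(3-hydroxypropyl)-7-methoxy-1-benzofuran-2-yl]-2-methoxyphenol | COc1cc(-c2cc3cc(CCCO)cc(OC)c3o2)ccc1O
A7 | alternative 3 | 4-benzyl-3-[(E)-3-(4-hydroxy-3-methoxyphenyl)prop-2-enoyl]-1,3-oxazolidin-2-one | COc1cc(/C=C/C(=O)N2C(=O)OCC2Cc2ccccc2)ccc1O
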